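The route rests on cutting ring B at C5'–C6' and C2'–C3'. Its C3'–C4'–C5' segment, with the E-geranyl chain on C5', is geranylacetone atom for atom. C6'–C1'–C2' together with C3 and C4 of ring C is an itaconate. One base-mediated Michael–Claisen annulation joins the two and closes ring B as a cyclohexane-1,3-dione that already has the 1',2',4',5' pattern of the target, so no substitution on an aromatic ring B is needed. The precursors are the E ketone and the potassium salt of itaconic acid 1-methyl ester, whose carboxylate arm is neither acidic nor electrophilic. Aromatisation, auxiliary-controlled hydroxymethylation (C2, C3 stereocentre), Mitsunobu etherification and Friedel–Crafts closure of ring C follow.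

Key step: step 2

Assumption: geranylacetone is bought as the single E isomer. "Geranyl" means (2E)-3,7-dimethylocta-2,6-dien-1-yl and TIPS means triisopropylsilyl. Isoflavanone locants (C2–C8a, C1'–C6') are also used for the early intermediates. The target SMILES corresponds to 3R.

Step 1
Reactants: 1 dimethyl itaconate
Product: 2 potassium 3-(methoxycarbonyl)but-3-enoate (potassium salt of itaconic acid 1-methyl ester)
Conditions: KOH (1.0 equiv), THF/H2O, 0 °C; Et2O wash; freeze-drying, then high vacuum
Reagents that add atoms: potassium hydroxide, [K+].[OH-]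
Why: Chemoselective half-saponification, in which hydroxide attacks the unconjugated, unhindered CH2CO2Me ester faster than the methacrylate-type ester and the carboxylate formed slows a second hydrolysis.

Step 2
Reactants: 3 (E)-geranylacetone; 2 potassium 3-(methoxycarbonyl)but-3-enoate
Product: 5 2-(5-geranyl-2,4-dioxocyclohexyl)acetic acid (diastereomer mixture), via potassium salt of the keto ester Michael adduct 4 (not isolated)
Conditions: KOt-Bu (2.2 equiv), 3 (1.5 equiv), THF/t-BuOH, 0 °C, 30 min; 2 (1.0 equiv) added over 2 h; 0 °C → rt; H2O, excess 3 extracted at high pH; aq. HCl to pH 3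
Reagents that add atoms: none
Why: KOt-Bu equilibrates the two enolates of 3, the more substituted C5' enolate adds to the CH2= terminus of 2 (C5'–C6'), proton transfer through t-BuOH moves the charge to the methyl carbon C3', and this enolate displaces methoxide from the only ester present (C2'–C3'), the acidic 1,3-dione being drained as its enolate so that the sequence runs forward. The closest known reaction type is the consecutive Michael–Claisen (3+3) annulation of methyl alkyl ketones with acrylates, which alkylates the internal methylene just as base-catalysed cyanoethylation of such ketones does. Ring B closes by a 6-(enolexo)-exo-trig acyl substitution, whereas closure through C5' would need a four-membered ring and the carboxylate of the arm is no electrophile. C1' and C5' arise as an uncontrolled diastereomer mixture, which does not matter because both become sp2 in step 4. The step needs Michael addition at the internal carbon, Claisen acylation at the methyl carbon and uptake of only one acceptor: enolate equilibration and the six-ring preference secure the first two, while slow addition of 2 to excess 3 and the negative charge of the first adduct disfavour a second addition. The arm is deliberately carried as a carboxylate, because in diester 1 the CH2 between alkene and ester is more acidic than the ketone and would divert material into mesaconate/citraconate isomerisation, Stobbe condensation with 3 and oligomerisation.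

Step 3
Reactants: 5 2-(5-geranyl-2,4-dioxocyclohexyl)acetic acid
Product: 6 triisopropylsilyl 2-[5-geranyl-2,4-bis(triisopropylsilyloxy)cyclohexa-2,4-dien-1-yl]acetate (drawn as one of two diene regioisomers that converge in step 4)
Conditions: TIPSOTf (3.3 equiv), Et3N (5 equiv), CH2Cl2, 0 °C → rt
Reagents that add atoms: triisopropylsilyl trifluoromethanesulfonate, CC(C)[Si](OS(=O)(=O)C(F)(F)F)(C(C)C)C(C)C
Why: Soft enolisation with a silyl triflate and a tertiary amine, in which O-silylation of the enolised dione gives a bis(silyloxy)allyl cation that loses the C1' or C5' proton, the acid is capped as its silyl ester, and the isolated alkenes stay untouched in the amine-buffered medium.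

Step 4
Reactants: 6 triisopropylsilyl 2-[5-geranyl-2,4-bis(triisopropylsilyloxy)cyclohexa-2,4-dien-1-yl]acetate
Product: 8 2-[5-geranyl-2,4-bis(triisopropylsilyloxy)phenyl]acetic acid, via aryl TIPS ester 7 (not isolated)
Conditions: DDQ (1.05 equiv), toluene, 0 °C; filtration; then LiOH (1.1 equiv), THF/H2O, 0 °C; aq. HCl to pH 4
Reagents that add atoms: none
Why: Quinone dehydrogenation of a silyloxycyclohexadiene, in which DDQ takes hydride from C6' to give an arenium ion stabilised by both silyloxy groups, loss of the last ring sp3 proton delivers the resorcinol bis(silyl ether) directly, and one equivalent of cold hydroxide then cleaves only the far more labile silyl ester.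

Step 5
Reactants: 8 2-[5-geranyl-2,4-bis(triisopropylsilyloxy)phenyl]acetic acid; 9 (4S)-4-benzyl-1,3-oxazolidin-2-one
Product: 11 (4S)-4-benzyl-3-{[5-geranyl-2,4-bis(triisopropylsilyloxy)phenyl]acetyl}-1,3-oxazolidin-2-one, via mixed pivalic anhydride 10 (not isolated)
Conditions: PivCl, Et3N, THF, −20 °C; then LiCl, 9, −20 °C → rt
Reagents that add atoms: pivaloyl chloride, CC(C)(C)C(=O)Cl (acyl group of 10 only)
Why: Mixed-anhydride N-acylation of the oxazolidinone under LiCl/Et3N activation, which needs neither strong base nor an acid chloride and so leaves the aryl silyl ethers alone.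

Step 6
Reactants: 11 (4S)-4-benzyl-3-{[5-geranyl-2,4-bis(triisopropylsilyloxy)phenyl]acetyl}-1,3-oxazolidin-2-one
Product: 13 (4S)-4-benzyl-3-{(2R)-2-[5-geranyl-2,4-bis(triisopropylsilyloxy)phenyl]-3-hydroxypropanoyl}-1,3-oxazolidin-2-one, via chlorotitanium (Z)-enolate 12 (not isolated)
Conditions: TiCl4 (1.05 equiv), i-Pr2NEt (1.15 equiv), CH2Cl2, 0 °C; then 1,3,5-trioxane (1.1 equiv), TiCl4 (1.0 equiv), 0 °C; aq. NH4Cl
Reagents that add atoms: titanium tetrachloride, Cl[Ti](Cl)(Cl)Cl (metal of 12 only); 1,3,5-trioxane, C1OCOCO1 (one CH2O unit, the future C2)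
Why: Auxiliary-controlled hydroxymethylation of a chelated chlorotitanium (Z)-enolate (aldol-type addition to TiCl4-activated formaldehyde), in which the benzyl group shields one enolate face and the C1 electrophile enters from the other in the same sense as an enolate alkylation, which sets the future C3 as R.

Step 7
Reactants: 14 2-methylresorcinol
Product: 15 2-methyl-1,3-bis(triisopropylsilyloxy)benzene
Conditions: TIPSOTf (2.3 equiv), 2,6-lutidine, CH2Cl2, 0 °C → rt
Reagents that add atoms: triisopropylsilyl trifluoromethanesulfonate, CC(C)[Si](OS(=O)(=O)C(F)(F)F)(C(C)C)C(C)C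
Why: Standard phenol silylation, with the triflate chosen because both hydroxyl groups flank the methyl group.

Step 8
Reactants: 15 2-methyl-1,3-bis(triisopropylsilyloxy)benzene
Product: 17 4-methyl-3,5-bis(triisopropylsilyloxy)phenol, via aryl pinacol boronate 16 (not isolated)
Conditions: [Ir(OMe)(cod)]2 (1.5 mol %), dtbpy (3 mol %), B2pin2 (1.0 equiv), THF, 70 °C; then KHSO5 (as 2KHSO5·KHSO4·K2SO4), acetone/H2O, rt, 10 min
Reagents that add atoms: bis(pinacolato)diboron, CC1(C)OB(OC1(C)C)B1OC(C)(C)C(C)(C)O1 (boryl group of 16 only); potassium peroxymonosulfate, [K+].[O-]S(=O)(=O)OO (phenol oxygen, the future O1)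
Why: Sterically governed iridium-catalysed aromatic C–H borylation reaches only the C–H flanked by two hydrogens, and ipso-oxidation of the boronate in the same flask places the free hydroxyl para to the methyl group, so the two ortho carbons of 17 are equivalent.

Step 9
Reactants: 13 (4S)-4-benzyl-3-{(2R)-2-[5-geranyl-2,4-bis(triisopropylsilyloxy)phenyl]-3-hydroxypropanoyl}-1,3-oxazolidin-2-one; 17 4-methyl-3,5-bis(triisopropylsilyloxy)phenol
Product: 18 (4S)-4-benzyl-3-{(2R)-2-[5-geranyl-2,4-bis(triisopropylsilyloxy)phenyl]-3-[4-methyl-3,5-bis(triisopropylsilyloxy)phenoxy]propanoyl}-1,3-oxazolidin-2-one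
Conditions: PPh3, DIAD, toluene, 0 °C → rt
Reagents that add atoms: none
Why: Mitsunobu etherification by SN2 at the primary carbinol carbon, which leaves C3 untouched, while allylic 1,3-strain in the imide holds the C3–H bond in the carbonyl plane and so slows the competing elimination to the 2-arylacryloyl imide.

Step 10
Reactants: 18 (4S)-4-benzyl-3-{(2R)-2-[5-geranyl-2,4-bis(triisopropylsilyloxy)phenyl]-3-[4-methyl-3,5-bis(triisopropylsilyloxy)phenoxy]propanoyl}-1,3-oxazolidin-2-one
Product: 19 (2R)-2-[5-geranyl-2,4-bis(triisopropylsilyloxy)phenyl]-3-[4-methyl-3,5-bis(triisopropylsilyloxy)phenoxy]propanoic acid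
Conditions: LiOH (2 equiv), H2O2 (6 equiv), THF/H2O, 0 °C; then aq. Na2SO3; aq. HCl to pH 4
Reagents that add atoms: hydrogen peroxide, OO (as LiOOH; one oxygen of the carboxyl group)
Why: Hydroperoxide cleavage of the N-acyloxazolidinone, in which the weakly basic but strongly nucleophilic LiOOH attacks the exocyclic carbonyl at 0 °C faster than it removes the C3 proton, the resulting carboxylate no longer enolises, and aryl TIPS ethers and unactivated alkenes tolerate the medium.

Step 11
Reactants: 19 (2R)-2-[5-geranyl-2,4-bis(triisopropylsilyloxy)phenyl]-3-[4-methyl-3,5-bis(triisopropylsilyloxy)phenoxy]propanoic acid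
Product: 21 (3R)-3-[5-geranyl-2,4-bis(triisopropylsilyloxy)phenyl]-6-methyl-5,7-bis(triisopropylsilyloxy)chroman-4-one, via acid chloride 20 (not isolated)
Conditions: 1-chloro-N,N,2-trimethylprop-1-en-1-amine, CH2Cl2, 0 °C; then 2,6-di-tert-butyl-4-methylpyridine (1.5 equiv), SnCl4 (1.1 equiv), CH2Cl2 (0.01 M), −78 °C; pH 7 buffer at −78 °C
Reagents that add atoms: 1-chloro-N,N,2-trimethylprop-1-en-1-amine, CC(C)=C(Cl)N(C)C (chlorine of 20 only)
Why: Intramolecular Friedel–Crafts acylation closing ring C (C4–C4a), in which neutral chloroenamine activation avoids base and HCl, the attacked ring A carbon is activated by three oxygen substituents and is one of two equivalent sites so that only the 6-methyl-5,7-dioxygenated chromanone can form, and low temperature with a hindered pyridine as proton trap shields C3 and the geranyl alkenes from acid.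

Step 12
Reactants: 21 (3R)-3-[5-geranyl-2,4-bis(triisopropylsilyloxy)phenyl]-6-methyl-5,7-bis(triisopropylsilyloxy)chroman-4-one
Product: 22 (3R)-3-(5-geranyl-2,4-dihydroxyphenyl)-5,7-dihydroxy-6-methylchroman-4-one (CNP0348256.1)
Conditions: Bu4NF/AcOH (1:1, 4.5 equiv), THF, 0 °C
Reagents that add atoms: none
Why: Fluoride desilylation of the four aryl silyl ethers buffered with acetic acid, so that each phenoxide is protonated at once and the labile C3–H next to the C4 carbonyl is not exchanged.

Compound list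
1 | dimethyl itaconate | C=C(CC(=O)OC)C(=O)OC | starting material
2 | potassium 3-(methoxycarbonyl)but-3-enoate | C=C(CC(=O)[O-])C(=O)OC.[K+] | intermediate
3 | (E)-geranylacetone, (5E)-6,10-dimethylundeca-5,9-dien-2-one | CC(=O)CC/C=C(\C)CCC=C(C)C | starting material
4 | potassium (7E)-5-acetyl-3-(methoxycarbonyl)-8,12-dimethyltrideca-7,11-dienoate (Michael adduct, not isolated) | CC(=O)C(C/C=C(\C)CCC=C(C)C)CC(CC(=O)[O-])C(=O)OC.[K+] | intermediate
5 | 2-(5-geranyl-2,4-dioxocyclohexyl)acetic acid (diastereomer mixture) | OC(=O)CC1CC(C/C=C(\C)CCC=C(C)C)C(=O)CC1=O | intermediate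
6 | triisopropylsilyl 2-[5-geranyl-2,4-bis(triisopropylsilyloxy)cyclohexa-2,4-dien-1-yl]acetate | CC(C)=CCC/C(C)=C/CC1=C(O[Si](C(C)C)(C(C)C)C(C)C)C=C(O[Si](C(C)C)(C(C)C)C(C)C)C(CC(=O)O[Si](C(C)C)(C(C)C)C(C)C)C1 | intermediate
7 | triisopropylsilyl 2-[5-geranyl-2,4-bis(triisopropylsilyloxy)phenyl]acetate (not isolated) | CC(C)=CCC/C(C)=C/Cc1cc(CC(=O)O[Si](C(C)C)(C(C)C)C(C)C)c(O[Si](C(C)C)(C(C)C)C(C)C)cc1O[Si](C(C)C)(C(C)C)C(C)C | intermediate
8 | 2-[5-geranyl-2,4-bis(triisopropylsilyloxy)phenyl]acetic acid | CC(C)=CCC/C(C)=C/Cc1cc(CC(=O)O)c(O[Si](C(C)C)(C(C)C)C(C)C)cc1O[Si](C(C)C)(C(C)C)C(C)C | intermediate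
9 | (4S)-4-benzyl-1,3-oxazolidin-2-one | O=C1N[C@@H](Cc2ccccc2)CO1 | starting material
10 | mixed anhydride of 8 and pivalic acid (not isolated) | CC(C)=CCC/C(C)=C/Cc1cc(CC(=O)OC(=O)C(C)(C)C)c(O[Si](C(C)C)(C(C)C)C(C)C)cc1O[Si](C(C)C)(C(C)C)C(C)C | intermediate
11 | (4S)-4-benzyl-3-{[5-geranyl-2,4-bis(triisopropylsilyloxy)phenyl]acetyl}-1,3-oxazolidin-2-one | CC(C)=CCC/C(C)=C/Cc1cc(CC(=O)N2[C@@H](Cc3ccccc3)COC2=O)c(O[Si](C(C)C)(C(C)C)C(C)C)cc1O[Si](C(C)C)(C(C)C)C(C)C | intermediate
12 | trichlorotitanium (Z)-enolate of 11 (not isolated) | Cl[Ti](Cl)(Cl)O/C(=C\c1cc(C/C=C(\C)CCC=C(C)C)c(O[Si](C(C)C)(C(C)C)C(C)C)cc1O[Si](C(C)C)(C(C)C)C(C)C)N1[C@@H](Cc2ccccc2)COC1=O | intermediate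
13 | (4S)-4-benzyl-3-{(2R)-2-[5-geranyl-2,4-bis(triisopropylsilyloxy)phenyl]-3-hydroxypropanoyl}-1,3-oxazolidin-2-one | CC(C)=CCC/C(C)=C/Cc1cc([C@@H](C(=O)N2[C@@H](Cc3ccccc3)COC2=O)CO)c(O[Si](C(C)C)(C(C)C)C(C)C)cc1O[Si](C(C)C)(C(C)C)C(C)C | intermediate
14 | 2-methylresorcinol | Cc1c(O)cccc1O | starting material
15 | 2-methyl-1,3-bis(triisopropylsilyloxy)benzene | Cc1c(O[Si](C(C)C)(C(C)C)C(C)C)cccc1O[Si](C(C)C)(C(C)C)C(C)C | intermediate
16 | 2-[4-methyl-3,5-bis(triisopropylsilyloxy)phenyl]-4,4,5,5-tetramethyl-1,3,2-dioxaborolane (not isolated) | Cc1c(O[Si](C(C)C)(C(C)C)C(C)C)cc(B2OC(C)(C)C(C)(C)O2)cc1O[Si](C(C)C)(C(C)C)C(C)C | intermediate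
17 | 4-methyl-3,5-bis(triisopropylsilyloxy)phenol | Cc1c(O[Si](C(C)C)(C(C)C)C(C)C)cc(O)cc1O[Si](C(C)C)(C(C)C)C(C)C | intermediate
18 | (4S)-4-benzyl-3-{(2R)-2-[5-geranyl-2,4-bis(triisopropylsilyloxy)phenyl]-3-[4-methyl-3,5-bis(triisopropylsilyloxy)phenoxy]propanoyl}-1,3-oxazolidin-2-one | CC(C)=CCC/C(C)=C/Cc1cc([C@@H](C(=O)N2[C@@H](Cc3ccccc3)COC2=O)COc2cc(O[Si](C(C)C)(C(C)C)C(C)C)c(C)c(O[Si](C(C)C)(C(C)C)C(C)C)c2)c(O[Si](C(C)C)(C(C)C)C(C)C)cc1O[Si](C(C)C)(C(C)C)C(C)C | intermediate
19 | (2R)-2-[5-geranyl-2,4-bis(triisopropylsilyloxy)phenyl]-3-[4-methyl-3,5-bis(triisopropylsilyloxy)phenoxy]propanoic acid | CC(C)=CCC/C(C)=C/Cc1cc([C@@H](C(=O)O)COc2cc(O[Si](C(C)C)(C(C)C)C(C)C)c(C)c(O[Si](C(C)C)(C(C)C)C(C)C)c2)c(O[Si](C(C)C)(C(C)C)C(C)C)cc1O[Si](C(C)C)(C(C)C)C(C)C | intermediate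
20 | (2R)-acid chloride of 19 (not isolated) | CC(C)=CCC/C(C)=C/Cc1cc([C@@H](C(=O)Cl)COc2cc(O[Si](C(C)C)(C(C)C)C(C)C)c(C)c(O[Si](C(C)C)(C(C)C)C(C)C)c2)c(O[Si](C(C)C)(C(C)C)C(C)C)cc1O[Si](C(C)C)(C(C)C)C(C)C | intermediate
21 | (3R)-3-[5-geranyl-2,4-bis(triisopropylsilyloxy)phenyl]-6-methyl-5,7-bis(triisopropylsilyloxy)chroman-4-one | CC(C)=CCC/C(C)=C/Cc1cc([C@@H]2COc3cc(O[Si](C(C)C)(C(C)C)C(C)C)c(C)c(O[Si](C(C)C)(C(C)C)C(C)C)c3C2=O)c(O[Si](C(C)C)(C(C)C)C(C)C)cc1O[Si](C(C)C)(C(C)C)C(C)C | intermediate
22 | (3R)-3-(5-geranyl-2,4-dihydroxyphenyl)-5,7-dihydroxy-6-methylchroman-4-one | CC(C)=CCC/C(C)=C/Cc1cc([C@@H]2COc3cc(O)c(C)c(O)c3C2=O)c(O)cc1O | target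

Total step count: 12. Longest linear sequence: 10 (steps 1–6 and 9–12). Steps 7 and 8 form the ring A branch.

Steps most likely to fail

1. Step 2.
- **Risk:** Carbon–carbon bond formation at the internal carbon may lose out to attack through the methyl carbon, to a second conjugate addition, to self-condensation of the ketone, or to plain non-reaction of a poorly soluble, anionic acceptor.
- **Fallback:** it sets out from 1 and comes back at 5.
  - Methyl acetoacetate is added to 1 with catalytic NaOMe in MeOH. The only base then present is the stabilised acetoacetate enolate, which is too weak to deprotonate 1. The Michael addition should give trimethyl 5-oxohexane-1,2,4-tricarboxylate F1.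
  - C-Alkylation of its acetoacetate carbon with geranyl bromide (K2CO3, acetone) fixes the position and the E geometry of the chain in trimethyl 4-geranyl-5-oxohexane-1,2,4-tricarboxylate F2.
  - Krapcho demethoxycarbonylation (LiCl, wet DMSO, 140 °C) removes only the β-keto ester carboxyl. It gives dimethyl 2-[(4E)-2-acetyl-5,9-dimethyldeca-4,8-dienyl]butanedioate F3, in which only the methyl carbon can close a six-membered ring.
  - KOt-Bu in THF then effects the Claisen closure to methyl 2-(5-geranyl-2,4-dioxocyclohexyl)acetate F4. Aqueous LiOH added to the same flask saponifies the arm ester to 5.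

2. Step 11.
- **Risk:** The configuration at C3 may erode through ketene or enol formation from the activated acyl species or from the tin-bound ketone. This matters most if closure at a carbon flanked by a bulky silyloxy group is slow.
- **Fallback:** it sets out from 21 of lowered enantiomeric purity and comes back at 21.
  - Asymmetric transfer hydrogenation under dynamic kinetic resolution is used (RuCl[(R,R)-TsDPEN](p-cymene), HCO2H/Et3N, EtOAc, rt to 40 °C). It turns the lability of C3 to advantage: the amine racemises the ketone while the catalyst reduces the 3R enantiomer from one face. This should give (3R,4R)-cis-3-[5-geranyl-2,4-bis(triisopropylsilyloxy)phenyl]-6-methyl-5,7-bis(triisopropylsilyloxy)chroman-4-ol F5.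
  - Oxidation with Dess–Martin periodinane buffered with NaHCO3 (CH2Cl2, 0 °C) returns the ketone without touching C3.

3. Step 6.
- **Risk:** Lewis-acid-activated formaldehyde may engage the nucleophilic trisubstituted alkenes of the geranyl chain (Prins or ene pathway), and traces of HCl may add to them.
- **Fallback:** it sets out from 11 and comes back at 13.
  - The sodium (Z)-enolate (NaHMDS, THF, −78 °C) is alkylated with pinacol (iodomethyl)boronate. No Lewis acid is present and the facial sense is unchanged. This gives (4S)-4-benzyl-3-{(2S)-2-[5-geranyl-2,4-bis(triisopropylsilyloxy)phenyl]-3-(4,4,5,5-tetramethyl-1,3,2-dioxaborolan-2-yl)propanoyl}-1,3-oxazolidin-2-one F6. The descriptor changes only because boron ranks below carbon.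
  - Oxidation of the C–B bond with H2O2 in pH 7 phosphate buffer/THF at 0 °C gives 13.

Further compounds
F1 | step 2 | trimethyl 5-oxohexane-1,2,4-tricarboxylate | CC(=O)C(C(=O)OC)CC(CC(=O)OC)C(=O)OC
F2 | step 2 | trimethyl 4-geranyl-5-oxohexane-1,2,4-tricarboxylate | CC(=O)C(C/C=C(\C)CCC=C(C)C)(C(=O)OC)CC(CC(=O)OC)C(=O)OC
F3 | step 2 | dimethyl 2-[(4E)-2-acetyl-5,9-dimethyldeca-4,8-dienyl]butanedioate | CC(=O)C(C/C=C(\C)CCC=C(C)C)CC(CC(=O)OC)C(=O)OC
F4 | step 2 | methyl 2-(5-geranyl-2,4-dioxocyclohexyl)acetate | COC(=O)CC1CC(C/C=C(\C)CCC=C(C)C)C(=O)CC1=O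
F5 | step 11 | (3R,4R)-cis-3-[5-geranyl-2,4-bis(triisopropylsilyloxy)phenyl]-6-methyl-5,7-bis(triisopropylsilyloxy)chroman-4-ol | CC(C)=CCC/C(C)=C/Cc1cc([C@@H]2COc3cc(O[Si](C(C)C)(C(C)C)C(C)C)c(C)c(O[Si](C(C)C)(C(C)C)C(C)C)c3[C@@H]2O)c(O[Si](C(C)C)(C(C)C)C(C)C)cc1O[Si](C(C)C)(C(C)C)C(C)C
F6 | step 6 | (4S)-4-benzyl-3-{(2S)-2-[5-geranyl-2,4-bis(triisopropylsilyloxy)phenyl]-3-(4,4,5,5-tetramethyl-1,3,2-dioxaborolan-2-yl)propanoyl}-1,3-oxazolidin-2-one | CC(C)=CCC/C(C)=C/Cc1cc([C@@H](C(=O)N2[C@@H](Cc3ccccc3)COC2=O)CB2OC(C)(C)C(C)(C)O2)c(O[Si](C(C)C)(C(C)C)C(C)C)cc1O[Si](C(C)C)(C(C)C)C(C)C
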